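Late in the dusk run, at 120 s, product stands at 58.8 mM. The mean rate up to 30 s is 0.533 mM/s, and over the whole run it is 0.490 mM/s. So the curve bends gently, and two chemists read that bend differently.

| flask | starting material | partner | catalyst | time |
|---|---|---|---|---|
| dusk | 120 mM | 180 mM | 0.600 mM |  |
| autumn | 72.0 mM | 132 mM | 0.600 mM |  |
| winter | 120 mM | 540 mM | 0.600 mM |  |
| spring | 360 mM | 180 mM | 1.80 mM | 120 s |

| dusk run: time / s | dusk run: [product] / mM | autumn run: time / s | autumn run: [product] / mM | winter run: time / s | winter run: [product] / mM |
|---|---|---|---|---|---|
| 4.8 | 3.5 | 4.8 | 2.5 | 4.8 | 3.0 |
| 7.6 | 4.2 | 7.6 | 2.8 | 7.6 | 6.0 |
| 12 | 6.3 | 12 | 5.3 | 12 | 7.7 |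
| 19 | 11.0 | 19 | 8.7 | 19 | 13.6 |
| 30 | 16.0 | 30 | 12.8 | 30 | 21.7 |
| 48 | 26.0 | 48 | 20.4 | 48 | 33.0 |
| 76 | 37.5 | 76 | 29.7 | 76 | 51.9 |
| 120 | 58.8 | 120 | 43.3 | 120 | 78.5 |

(readings scatter by 0.6 mM)

- the power of [starting material] that the first rate follows, about the charge of the dusk run; measure it at two percent of starting material made into product (one fixed amount of product, the same in the runs compared)
- the power of [partner] that the first rate follows, about the charge of the dusk run; measure it at two percent of starting material made into product
- the autumn run starts with 48.0 mM less of starting material and of partner than the dusk run, and with no product. Compared where both hold the same amount of starting material, once fifteen percent of what the autumn run was charged with has turned into product, is the autumn run faster, slower or alike (within a tenth)?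
- product in the spring run at 120 s, as a share of the starting material charged

- Overall: starting material + partner -> product, with catalyst as catalyst.
- Constant volume, constant temperature.
- Bound and free are read together.
- An order is taken over about fifteen percent of the charge, up and down.

The spring flask is the one in dispute. Its partner is charged below its starting material, so the partner is the limiting reagent. Write P for product. Partner not yet turned into product, in whatever form, is then the charge minus P. Product therefore has its ceiling at 50.0% of the starting material charged.

The first chemist trusts the straight line. The spring run has 3.00 times the catalyst of the dusk run, so she takes 1.60 mM/s as its rate. Over 120 s that makes 192 mM, which is more than the partner charge. She says the spring run reaches the ceiling.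

The second chemist answers from the balance. The winter run, with more partner than the dusk run, averages 0.723 mM/s up to 30 s, so the rate follows partner. He treats starting material as saturating and writes rate = V·R/(R + K), with R the partner left and V the rate of the dusk catalyst load at unlimited partner. The dusk and winter rates give a reading of K, the partner half-point, the partner level at which the rate is half of V: 117 mM. They also give V = 0.880 mM/s.

Putting the balance into the rate and integrating gives his partner clock. The time to reach P is [P + K·ln(R0/(R0 − P))]/(c·V), where R0 is the partner charge and c the catalyst relative to the dusk run. For the spring run, the clock puts 144 mM at 126 s, so his own number lies slightly under the forecast's.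

He grants her the winter run. There, product at 120 s is 14.5% of the partner charged, and the mean rate over that time is 0.654 mM/s, against 0.723 mM/s up to 30 s.

The forecast gives 0.13 and 0.38 for the orders, alike for the comparison, and 40% for the spring run, “limited by partner depletion”.

The flask gives 0.064 and 0.42 for the orders, alike for the comparison, and 35.3% for the spring run, which is 127 mM of product and short of the ceiling.

    catalyst + starting material ⇌ catalyst-substrate complex, settled at all times (21.10 /M)
    catalyst-substrate complex + partner ⇌ ternary complex, settled at all times (18.50 /M)
    ternary complex → product + catalyst (1.620 /s)
    starting material + partner ⇌ idle substrate-reagent adduct, settled at all times (8.020 /M)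

The equations also hold partner in the idle substrate-reagent adduct, with K3 = 8.02 /M. The clock with the same K reaches the spring product at 103 s, earlier than the 120 s the spring run took. In the autumn run, the clock reaches half of the starting material charged at 83.3 s, and the flask took 94.4 s.

The runs were computed on assumed constants, and the scatter is random.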